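A one-step world, where free monomer adds to living ends and nothing comes back, has a rate that dies with the free monomer itself. The scheme here has a way back, and I wanted to see what that does to the rate.

    free monomer + initiator → living end + monomer in chains (k1 = 0.058 M⁻¹ s⁻¹)
    free monomer + living end → monomer in chains + living end, rate k2*[living end]*[free monomer] (k2 = 0.66 M⁻¹ s⁻¹)
    monomer in chains + living end → free monomer + living end, rate k3*[living end] as long as [monomer in chains] is above zero (k3 = 0.064 s⁻¹)
    free monomer → uncatalysed product (k4 = 1.2 × 10⁻⁵ s⁻¹)

| flask | free monomer | initiator | remark | time |
|---|---|---|---|---|
| midnight | 0.20 M | 10 mM | a single well-mixed tank run continuously and read at steady state, 80 min in it on average |  |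
| dusk | 0.20 M | 10 mM | everything together in a closed stirred flask, run for 80 min | 80 min |
| winter | 0.20 M (fed, over 64.0 min) | 10 mM | a stirred flask in which free monomer is dosed at a steady rate over 64.0 min without added volume, worked up at 80 min | 80 min |

- the stated concentrations are those of everything mixed, before any reaction; amounts are the same in each set-up
- the feed brings no volume worth counting
- run time (dusk): 80 min

- the set-up with the highest amount of monomer in chains at the outlet or at the end, in percent of the free monomer put in ("none" if the first two lie within 2 percentage points) (midnight / dusk / winter / none)
- amount of monomer in chains at the outlet or at the end, in percent of the free monomer put in, midnight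
- amount of monomer in chains at the outlet or at the end, in percent of the free monomer put in, dusk
- amount of monomer in chains at the outlet or at the end, in percent of the free monomer put in, winter

I reckoned the rate for the dusk flask, the closed one. No step in the scheme removes a living end, and with free monomer at its charge the initiator has a half-life of 59.8 s, much shorter than the run. So I reckoned with the living end at 10 mM. That is the concentration that sets the order, since with it steady the growth is pseudo-first-order.

With that living end and free monomer at its charge, the forward step came to 0.00132 M s⁻¹. The back step took away 6.40 × 10⁻⁴ M s⁻¹ while chains were present, which cut this reckoned net rate by a factor of 1.94. After that, the falling free monomer slowed it further, since the net rate is k2 × living end × (free monomer − k3/k2). I called k3/k2 the balance level, the concentration of free monomer at which steps 2 and 3 run equally fast: 0.0970 M.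

The excess above that level shrank by a factor of e every 2.53 min, and the run holds 31.7 such spans. What remained was the leak to uncatalysed product, at 1.16 × 10⁻⁶ M s⁻¹, much slower than the back step. Over the run I reckoned it at 2.79 % of the charge, so I committed to 48.7 % in chains for the dusk flask and reckoned no further.

The forecast gave 47.2 % for the midnight tank, 48.7 % for the dusk flask and 49.3 % for the winter flask, and called none, on the ground that “All three set-ups run into the same ceiling”.

The simulation gave 47.3 % for the midnight tank, 48.7 % for the dusk flask and 49.3 % for the winter flask, so the call was none, with the top two 0.60 percentage points apart. The dusk flask ended with 48.4 % of its charge as free monomer, and the balance level is 48.5 % of that charge. I then used the level on the winter flask left until 800 min. Counting the leak at the balance level for that whole time, I reckoned it at 27.9 % of the charge, which left 23.6 % in chains. The run read 24.2 %.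

(The constants are those of an exercise; the result is computed.)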